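## Analysis of the target

Kaempferol 3-O-sulfate is a flavonol. Ring A is a phloroglucinol-type benzene ring (free OH at C5 and C7, the third oxygen is O1 at C8a), ring C is the γ-pyranone (O1, C2, C3, C4=O, C4a, C8a), and ring B is a 4-hydroxyphenyl group on C2. There are no stereocenters, and all fifteen skeletal carbons are sp2. The defining feature is the pair of neighbouring C–O bonds on ring C: the ring ether bond O1–C2 and the bond C3–O that carries the SO3H group, a hydrogen sulfate of an enol conjugated to the C4 carbonyl. This enol sulfate is the sensitive group. It is far more easily cleaved by acid than an aryl sulfate, so the late steps must be neutral or basic and the free acid can only be liberated at the very end. The regiochemical difficulty is that the oxygen to be sulfated (O3) is not the most reactive of the four hydroxyl oxygens: the hydroxyls at C7 and C4' are more acidic and react first with sulfating agents, while the one at C5 is hydrogen-bonded to C4=O. A second difficulty comes from the 5,7-dioxygenation of ring A: in an open-chain precursor the aroyl group then has two ortho substituents, and oxidative ring closures tend to give the five-membered benzofuranone instead of ring C. The vicinal pattern O1–C2 / C3–O–S is exactly what remains when a five-membered 1,2-cyclic sulfate is opened by an oxygen nucleophile, and the plan is built on this feature.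

## Retrosynthetic reasoning

In the open-chain precursors, Cα is the carbon next to the carbonyl (later C3) and Cβ is the benzylic carbon (later C2).

**13 to 12.** Only protecting groups and the counter-ion are removed. The two benzyl ethers on O5 and O7 fall by hydrogenolysis, a neutral operation that the enol sulfate tolerates, and sodium is exchanged for a proton last.

**12 to 11.** The C2=C3 double bond is taken back to C2–H / C3–H. This is an oxidation-level adjustment only. It is placed here because the ring closure below delivers an sp3 C2, and because in 11 the C2–H bond is para to a free ring B hydroxyl (hydridic) and the C3–H bond is α to C4=O (acidic), so this is the one place where dehydrogenation is easy.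

**11 to 8 (key disconnection).** The O1–C2 bond is cut, and the sulfate on O3 is read as one half of a cyclic sulfate that spans Cα and Cβ. The precursor 8 has no ring C and already holds the sulfur at the hexavalent level between the two oxygens. In the forward direction two aryl acetates are cleaved by an alkoxide to give 9. The ring B para-phenoxide ionises the benzylic C–O bond to the quinone methide 10, and the ring A phenoxide closes ring C onto the methide carbon. The cut is made here because it removes ring C and the regiochemical question of sulfation in one stroke: the sulfur never leaves O3, so no sulfating agent ever meets a phenol. The acetates act as an electronic switch. As esters they keep ring B electron-poor and the benzylic C–O bond of 8 intact; once cleaved they force ionisation at Cβ and nowhere else.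

**8 to 6.** Both S–O bonds are cut. The cyclic sulfate comes from the syn-diol 6 through the cyclic sulfite 7 and oxidation at sulfur.

**6 to 5.** Both new C–O bonds come from syn-dihydroxylation of the chalcone alkene. No chiral ligand is needed: the Cβ center is erased in 10 and both centers in 12.

**5 to 4 to 2 + 3.** The two ester bonds are cut first. The Cα=Cβ bond is then cut by an aldol condensation, the only C–C bond formation of the route, which joins the C8 unit of ring A to the C7 unit of ring B. Benzyl ethers are chosen for ring A because they survive the aldol base, the oxidants and the alkoxide trigger, and leave under neutral conditions.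

**2 to 1.** The two benzyl ethers go onto the para hydroxyl and onto one of the two ortho hydroxyls; the remaining ortho hydroxyl stays hydrogen-bonded to the acetyl carbonyl and is left free.

## Alternatives that were turned down

Alternative 1: the textbook route. O1–C2 and C3–O are disconnected at the chalcone level. Algar–Flynn–Oyamada oxidation of chalcone A1 with alkaline peroxide would give the 3-hydroxyflavone A2 directly. Its only free hydroxyl would then be sulfated with a sulfur trioxide–amine complex and the benzyl groups removed, five operations in all. It was turned down on structure and mechanism, not on length. In A1 the aroyl group has two ortho oxygen substituents and is twisted out of the enone plane. Closure to ring C then competes with attack of the same phenoxide at Cα, which closes the five-membered benzofuranone skeleton; this bias is inherent in the 5,7-dioxygenation of the target. The C3–O bond and the O–S bond are also made in separate operations, so the position of the sulfate rests on protecting-group bookkeeping alone.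

Alternative 2: ring expansion of a benzofuranone (Auwers flavonol synthesis). The aurone A3, reachable by one aldol condensation, would be brominated across its exocyclic C=C bond and treated with alkali. Base adds at C2, the five-membered ring opens to a phenoxide-bearing 1,2-diketone, and the phenoxide recloses onto the benzylic carbon, so the skeleton changes from benzofuranone to chromone and A2 results. It was turned down because in A3 the C3 carbonyl is conjugated to the ether oxygens at C4 and C6 and is a poor electrophile, so loss of hydrogen bromide back to A3 should outrun ring opening. Ring A of A3 also has two CH positions each flanked by two oxygens and would itself be brominated. The sulfate would still have to be introduced afterwards, so nothing is gained over Alternative 1.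

Alternative 3: three-component assembly of ring C. Palladium-catalysed carbonylative Sonogashira coupling–annulation of iodophenol A4, alkyne A5 and a one-carbon carbonyl unit from the gas phase would form C4–C4a, C3–C4 and O1–C2 in one operation and give flavone A6. It was turned down because the operation delivers C3 as C–H. The C3–O bond (oxidation of A6 to A2) and the O–S bond need two further steps, so the hardest feature of the target is untouched by the key step. The ynone intermediate can also close 5-exo-dig to the aurone skeleton as well as 6-endo-dig. A4 is not a trivial building block either, since iodination must be steered to the position between the hydroxyl and one benzyloxy group. The operation count (about six) would be lower, but none of the selectivity problems is solved.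

Key step: step 6

Remark on the chemistry: the sulfate monoesters 11 and 12 are carried as sodium salts and the hydrogen sulfate form drawn for the target is liberated only in the last operation. Compounds 6 to 11 are racemic and one enantiomer is drawn; both stereocenters are erased in step 7.

## Route

Step 1
Reactants: 1 2',4',6'-trihydroxyacetophenone
Product: 2 1-[2,4-bis(benzyloxy)-6-hydroxyphenyl]ethan-1-one
Conditions: BnBr (2.1 equiv), K2CO3 (2.2 equiv), DMF, 0 → 25 °C
Reagents that add atoms: benzyl bromide, BrCc1ccccc1
Why: Williamson etherification; the acetyl carbonyl can chelate only one ortho hydroxyl, which is the least acidic and least nucleophilic, so two equivalents of halide should alkylate the para and the other ortho oxygen and stop there.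

Step 2
Reactants: 2 1-[2,4-bis(benzyloxy)-6-hydroxyphenyl]ethan-1-one; 3 4-hydroxybenzaldehyde
Product: 4 (E)-1-[2,4-bis(benzyloxy)-6-hydroxyphenyl]-3-(4-hydroxyphenyl)prop-2-en-1-one
Conditions: KOH (50% aq., excess), EtOH, 25 °C, 48 h; then cold 1 M HCl to pH 5
Reagents that add atoms: none
Why: Claisen–Schmidt aldol condensation; the methyl ketone enolate adds to the aldehyde (which reacts, more slowly, as its phenoxide) and E1cB loss of water should give the (E)-enone, while the benzyl ethers are inert to KOH.

Step 3
Reactants: 4 (E)-1-[2,4-bis(benzyloxy)-6-hydroxyphenyl]-3-(4-hydroxyphenyl)prop-2-en-1-one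
Product: 5 4-[(E)-3-[2-(acetyloxy)-4,6-bis(benzyloxy)phenyl]-3-oxoprop-1-en-1-yl]phenyl acetate
Conditions: Ac2O (3 equiv), pyridine, DMAP (5 mol %), CH2Cl2, 0 → 25 °C
Reagents that add atoms: acetic anhydride, CC(=O)OC(C)=O
Why: DMAP-catalysed O-acylation of both phenols, the chelated one included; the esters block premature flavanone closure and make ring B electron-poor for steps 4 and 5.

Step 4
Reactants: 5 4-[(E)-3-[2-(acetyloxy)-4,6-bis(benzyloxy)phenyl]-3-oxoprop-1-en-1-yl]phenyl acetate
Product: 6 rac-(2S,3R)-1-[2-(acetyloxy)-4,6-bis(benzyloxy)phenyl]-3-[4-(acetyloxy)phenyl]-2,3-dihydroxypropan-1-one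
Conditions: OsO4 (2 mol %), NMO (1.5 equiv), citric acid (1 equiv), acetone/tBuOH/H2O, 25 °C
Reagents that add atoms: N-methylmorpholine N-oxide, C[N+]1([O-])CCOCC1; water, O
Why: osmium-catalysed syn-dihydroxylation with an amine N-oxide as terminal oxidant; suprafacial addition to the (E)-alkene should give the racemic syn (threo) diol, and the citric acid keeps the medium slightly acidic, which speeds turnover for electron-poor alkenes and protects the aryl acetates and the ketol from retro-aldol cleavage.

Step 5
Reactants: 6 rac-(2S,3R)-1-[2-(acetyloxy)-4,6-bis(benzyloxy)phenyl]-3-[4-(acetyloxy)phenyl]-2,3-dihydroxypropan-1-one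
Product: 8 rac-(4S,5R)-4-[2-(acetyloxy)-4,6-bis(benzyloxy)benzoyl]-5-[4-(acetyloxy)phenyl]-1,3,2-dioxathiolane 2,2-dioxide, via cyclic sulfite 7 (not isolated)
Conditions: SOCl2 (1.5 equiv), pyridine (3 equiv), CH2Cl2, 0 °C; then RuCl3·xH2O (1 mol %), NaIO4 (1.5 equiv), MeCN/H2O, 0 °C, 20 min
Reagents that add atoms: thionyl chloride, O=S(Cl)Cl; sodium periodate, [Na+].[O-]I(=O)(=O)=O
Why: two-stage cyclic sulfate synthesis (cyclic sulfite formation, then RuO4-catalysed oxidation at sulfur); the syn diol should give the trans ring, the acetylated ring B keeps the benzylic C–O bond from ionising, and the acyl- and acetoxy-substituted ring A should tolerate the brief, cold exposure to the oxidant.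

Step 6
Reactants: 8 rac-(4S,5R)-4-[2-(acetyloxy)-4,6-bis(benzyloxy)benzoyl]-5-[4-(acetyloxy)phenyl]-1,3,2-dioxathiolane 2,2-dioxide
Product: 11 sodium trans-5,7-bis(benzyloxy)-2-(4-hydroxyphenyl)-4-oxochroman-3-yl sulfate (racemic), via bisphenoxide cyclic sulfate 9 (not isolated), via para-quinone methide sulfate 10 (not isolated)
Conditions: NaOMe (2.1 equiv), THF/MeOH (10:1), −30 → 0 °C; then AcOH (1.0 equiv)
Reagents that add atoms: sodium methoxide, [Na+].[O-]C
Why: Methoxide transesterifies both aryl acetates to give 9; the ring B para-phenoxide then expels the benzylic C–O bond of the cyclic sulfate (vinylogous E1cB) to give the quinone methide 10, in which the former ring survives as a sulfate monoester anion on Cα, and the ring A phenoxide adds to the methide carbon to form O1–C2. The closest known reaction types are the opening of 1,2-cyclic sulfates by oxygen nucleophiles to β-alkoxy sulfate monoesters and the intramolecular oxa-1,6-addition of phenoxides to para-quinone methides. Ring C is closed in the 6-exo-trig mode onto the exocyclic methide bond (6-exo-tet if displacement precedes ionisation, which forms the same bond). C2 is set trans to the C3 sulfate under thermodynamic control, both substituents equatorial and C3 able to epimerise through its enolate, but no stereocontrol is needed because both centers are erased in step 7. The selectivity required is attack at Cβ and not 5-exo-tet attack at Cα; it is secured because ionisation leaves Cα with a sulfate monoanion, which is no leaving group, and because a fast, stoichiometric alkoxide at low temperature should cleave both esters before direct displacement at the secondary Cα can compete. Base-induced opening of the cyclic sulfate at the acidic Cα–H would give an enol sulfate chalcone that closes by oxa-Michael addition to the same product, so this side path converges. The sulfate monoester anion and the benzyl ethers are inert to methoxide, and the limited amount of base should prevent retro-oxa-Michael opening of the product.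

Step 7
Reactants: 11 sodium trans-5,7-bis(benzyloxy)-2-(4-hydroxyphenyl)-4-oxochroman-3-yl sulfate (racemic)
Product: 12 sodium 5,7-bis(benzyloxy)-2-(4-hydroxyphenyl)-4-oxo-4H-chromen-3-yl sulfate
Conditions: DDQ (1.2 equiv), 1,4-dioxane/DMF (9:1), 25 → 50 °C
Reagents that add atoms: none
Why: quinone dehydrogenation of a flavanone; DDQ should abstract hydride from C2–H, which is benzylic, α to O1 and para to the free ring B hydroxyl, and loss of the acidic C3–H then gives the C2=C3 bond, with the sulfate monoanion and benzyl ethers untouched.

Step 8
Reactants: 12 sodium 5,7-bis(benzyloxy)-2-(4-hydroxyphenyl)-4-oxo-4H-chromen-3-yl sulfate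
Product: 13 kaempferol 3-O-sulfate [5,7-dihydroxy-2-(4-hydroxyphenyl)-4-oxo-4H-chromen-3-yl hydrogen sulfate]
Conditions: H2 (1 atm), 10% Pd/C, MeOH/THF, 25 °C; then 0.1 M HCl (1.0 equiv), 0 °C, C18 desalting
Reagents that add atoms: none
Why: hydrogenolysis of benzyl aryl ethers over palladium on carbon; the tetrasubstituted C2=C3 bond and the sulfate ester should not be reduced, the neutral medium preserves the enol sulfate, and one equivalent of cold dilute acid exchanges sodium for a proton.

## Compound list

1 | 2',4',6'-trihydroxyacetophenone [1-(2,4,6-trihydroxyphenyl)ethan-1-one] | CC(=O)c1c(O)cc(O)cc1O | starting material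
2 | 1-[2,4-bis(benzyloxy)-6-hydroxyphenyl]ethan-1-one | CC(=O)c1c(O)cc(OCc2ccccc2)cc1OCc1ccccc1 | intermediate
3 | 4-hydroxybenzaldehyde | O=Cc1ccc(O)cc1 | starting material
4 | (E)-1-[2,4-bis(benzyloxy)-6-hydroxyphenyl]-3-(4-hydroxyphenyl)prop-2-en-1-one | O=C(/C=C/c1ccc(O)cc1)c1c(O)cc(OCc2ccccc2)cc1OCc1ccccc1 | intermediate
5 | 4-[(E)-3-[2-(acetyloxy)-4,6-bis(benzyloxy)phenyl]-3-oxoprop-1-en-1-yl]phenyl acetate | CC(=O)Oc1ccc(/C=C/C(=O)c2c(OC(C)=O)cc(OCc3ccccc3)cc2OCc2ccccc2)cc1 | intermediate
6 | rac-(2S,3R)-1-[2-(acetyloxy)-4,6-bis(benzyloxy)phenyl]-3-[4-(acetyloxy)phenyl]-2,3-dihydroxypropan-1-one (syn diol, one enantiomer drawn) | CC(=O)Oc1cc(OCc2ccccc2)cc(OCc2ccccc2)c1C(=O)[C@@H](O)[C@H](O)c1ccc(OC(C)=O)cc1 | intermediate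
7 | rac-(4S,5R)-4-[2-(acetyloxy)-4,6-bis(benzyloxy)benzoyl]-5-[4-(acetyloxy)phenyl]-1,3,2-dioxathiolane 2-oxide (trans cyclic sulfite, both configurations at sulfur) | CC(=O)Oc1cc(OCc2ccccc2)cc(OCc2ccccc2)c1C(=O)[C@H]3OS(=O)O[C@@H]3c4ccc(OC(C)=O)cc4 | intermediate (not isolated)
8 | rac-(4S,5R)-4-[2-(acetyloxy)-4,6-bis(benzyloxy)benzoyl]-5-[4-(acetyloxy)phenyl]-1,3,2-dioxathiolane 2,2-dioxide (trans cyclic sulfate) | CC(=O)Oc1cc(OCc2ccccc2)cc(OCc2ccccc2)c1C(=O)[C@H]3OS(=O)(=O)O[C@@H]3c4ccc(OC(C)=O)cc4 | intermediate
9 | disodium salt of rac-(4S,5R)-4-[2,4-bis(benzyloxy)-6-oxidobenzoyl]-5-(4-oxidophenyl)-1,3,2-dioxathiolane 2,2-dioxide | [Na+].[Na+].[O-]c1cc(OCc2ccccc2)cc(OCc2ccccc2)c1C(=O)[C@H]3OS(=O)(=O)O[C@@H]3c4ccc([O-])cc4 | intermediate (not isolated)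
10 | disodium 1-[2,4-bis(benzyloxy)-6-oxidophenyl]-1-oxo-3-(4-oxocyclohexa-2,5-dien-1-ylidene)propan-2-yl sulfate (racemic, one enantiomer drawn) | [Na+].[Na+].[O-]c1cc(OCc2ccccc2)cc(OCc2ccccc2)c1C(=O)[C@@H](OS(=O)(=O)[O-])C=C3C=CC(=O)C=C3 | intermediate (not isolated)
11 | sodium trans-5,7-bis(benzyloxy)-2-(4-hydroxyphenyl)-4-oxochroman-3-yl sulfate (racemic, (2S,3S) enantiomer drawn) | Oc1ccc(cc1)[C@H]1[C@@H](C(=O)c2c(OCc3ccccc3)cc(OCc3ccccc3)cc2O1)OS(=O)(=O)[O-].[Na+] | intermediate
12 | sodium 5,7-bis(benzyloxy)-2-(4-hydroxyphenyl)-4-oxo-4H-chromen-3-yl sulfate | [Na+].[O-]S(=O)(=O)Oc1c(-c2ccc(O)cc2)oc2cc(OCc3ccccc3)cc(OCc3ccccc3)c2c1=O | intermediate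
13 | kaempferol 3-O-sulfate [5,7-dihydroxy-2-(4-hydroxyphenyl)-4-oxo-4H-chromen-3-yl hydrogen sulfate] | O=c1c(OS(=O)(=O)O)c(-c2ccc(O)cc2)oc2cc(O)cc(O)c12 | target

## Step count and least certain steps

Total: 8 steps. Longest linear sequence: 8 steps (1 to 13); aldehyde 3 enters in step 2.

**Step 6 (key step).** Three processes could go wrong. The first is displacement at Cα by the ring A phenoxide before ring B has been unmasked, a 5-exo-tet closure that builds the five-membered benzofuranone skeleton and puts the sulfate on the benzylic oxygen. The second is interception of the quinone methide by methanol or methoxide instead of by the internal phenoxide. The third is retro-oxa-Michael opening of ring C if base is in excess. The fallback forms ring C first and introduces the sulfate with a reagent afterwards, using established flavonoid chemistry. It sets out from 2. Claisen–Schmidt condensation of 2 with 4-(benzyloxy)benzaldehyde (KOH, EtOH) gives (E)-1-[2,4-bis(benzyloxy)-6-hydroxyphenyl]-3-[4-(benzyloxy)phenyl]prop-2-en-1-one F1. Oxidative cyclisation (I2 cat., DMSO, 120 °C) gives 5,7-bis(benzyloxy)-2-[4-(benzyloxy)phenyl]-4H-chromen-4-one F2. Epoxidation of the C2=C3 bond with dimethyldioxirane (acetone/CH2Cl2, 0 °C) and acid-catalysed opening (TsOH cat.) gives 5,7-bis(benzyloxy)-2-[4-(benzyloxy)phenyl]-3-hydroxy-4H-chromen-4-one F3, whose only free hydroxyl is on C3. Sulfation (SO3·pyridine, pyridine, 25 °C; NaHCO3) gives sodium 5,7-bis(benzyloxy)-2-[4-(benzyloxy)phenyl]-4-oxo-4H-chromen-3-yl sulfate F4. Hydrogenolysis and acidification under the conditions of step 8 bring the sequence back to the route at 13.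

**Step 5.** Pyridine may trigger β-elimination through the acidic Cα–H while the sulfite forms. The oxidant may attack the benzyloxy-substituted ring A or the benzylic CH2 groups during the oxidation at sulfur. The cyclic sulfate may also open hydrolytically at the benzylic carbon in the aqueous medium. The fallback uses no cyclic sulfate and no oxidant. It sets out from 6. Exhaustive O-sulfation of both hydroxyls (SO3·pyridine, DMF, 25 °C; NaHCO3) gives disodium rac-(2S,3R)-1-[2-(acetyloxy)-4,6-bis(benzyloxy)phenyl]-3-[4-(acetyloxy)phenyl]-1-oxopropane-2,3-diyl bis(sulfate) F5. Treatment with NaOMe (2.1 equiv, THF/MeOH, 0 → 40 °C) cleaves both acetates. The ring B para-phenoxide then expels the benzylic sulfate as sulfate dianion to give 10, which closes as in step 6, and the sequence comes back to the route at 11. In F5 the Cα sulfate is a monoanion throughout, so displacement at Cα cannot compete. The weaker point is that departure of a sulfate dianion needs warming.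

**Step 7.** Hydride abstraction from C2 may be slow. The quinone may degrade the free phenol oxidatively. The acidic hydroquinone by-product may also cleave the newly formed enol sulfate. The fallback replaces hydride abstraction by enol silane formation and palladium-mediated β-hydride elimination (Saegusa–Ito oxidation). It sets out from 11. Soft enolisation (TMSOTf, Et3N, CH2Cl2, 0 °C) gives sodium 5,7-bis(benzyloxy)-4-[(trimethylsilyl)oxy]-2-{4-[(trimethylsilyl)oxy]phenyl}-2H-chromen-3-yl sulfate F6. Treatment with Pd(OAc)2 (divalent palladium, 1.1 equiv, MeCN, 25 °C) places palladium on C3 and eliminates the C2 hydrogen; aqueous work-up removes the aryl silyl ether, and the sequence comes back to the route at 12.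

## Further compounds

F1 | step 6 | (E)-1-[2,4-bis(benzyloxy)-6-hydroxyphenyl]-3-[4-(benzyloxy)phenyl]prop-2-en-1-one | O=C(/C=C/c1ccc(OCc2ccccc2)cc1)c1c(O)cc(OCc2ccccc2)cc1OCc1ccccc1
F2 | step 6 | 5,7-bis(benzyloxy)-2-[4-(benzyloxy)phenyl]-4H-chromen-4-one | O=c1cc(-c2ccc(OCc3ccccc3)cc2)oc2cc(OCc3ccccc3)cc(OCc3ccccc3)c12
F3 | step 6 | 5,7-bis(benzyloxy)-2-[4-(benzyloxy)phenyl]-3-hydroxy-4H-chromen-4-one | O=c1c(O)c(-c2ccc(OCc3ccccc3)cc2)oc2cc(OCc3ccccc3)cc(OCc3ccccc3)c12
F4 | step 6 | sodium 5,7-bis(benzyloxy)-2-[4-(benzyloxy)phenyl]-4-oxo-4H-chromen-3-yl sulfate | O=c1c(OS(=O)(=O)[O-])c(-c2ccc(OCc3ccccc3)cc2)oc2cc(OCc3ccccc3)cc(OCc3ccccc3)c12.[Na+]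
F5 | step 5 | disodium rac-(2S,3R)-1-[2-(acetyloxy)-4,6-bis(benzyloxy)phenyl]-3-[4-(acetyloxy)phenyl]-1-oxopropane-2,3-diyl bis(sulfate) | CC(=O)Oc1cc(OCc2ccccc2)cc(OCc2ccccc2)c1C(=O)[C@@H](OS(=O)(=O)[O-])[C@H](OS(=O)(=O)[O-])c1ccc(OC(C)=O)cc1.[Na+].[Na+]
F6 | step 7 | sodium 5,7-bis(benzyloxy)-4-[(trimethylsilyl)oxy]-2-{4-[(trimethylsilyl)oxy]phenyl}-2H-chromen-3-yl sulfate (racemic, one enantiomer drawn) | C[Si](C)(C)Oc1ccc(cc1)[C@H]1C(OS(=O)(=O)[O-])=C(O[Si](C)(C)C)c2c(OCc3ccccc3)cc(OCc3ccccc3)cc2O1.[Na+]
A1 | alternative 1 | (E)-1-[2,4-bis(benzyloxy)-6-hydroxyphenyl]-3-[4-(benzyloxy)phenyl]prop-2-en-1-one | O=C(/C=C/c1ccc(OCc2ccccc2)cc1)c1c(O)cc(OCc2ccccc2)cc1OCc1ccccc1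
A2 | alternative 1 | 5,7-bis(benzyloxy)-2-[4-(benzyloxy)phenyl]-3-hydroxy-4H-chromen-4-one | O=c1c(O)c(-c2ccc(OCc3ccccc3)cc2)oc2cc(OCc3ccccc3)cc(OCc3ccccc3)c12
A3 | alternative 2 | (Z)-4,6-bis(benzyloxy)-2-[4-(benzyloxy)benzylidene]benzofuran-3(2H)-one | O=C1/C(=C/c2ccc(OCc3ccccc3)cc2)Oc2cc(OCc3ccccc3)cc(OCc3ccccc3)c12
A4 | alternative 3 | 3,5-bis(benzyloxy)-2-iodophenol | Oc1cc(OCc2ccccc2)cc(OCc2ccccc2)c1I
A5 | alternative 3 | 1-(benzyloxy)-4-ethynylbenzene | C#Cc1ccc(OCc2ccccc2)cc1
A6 | alternative 3 | 5,7-bis(benzyloxy)-2-[4-(benzyloxy)phenyl]-4H-chromen-4-one | O=c1cc(-c2ccc(OCc3ccccc3)cc2)oc2cc(OCc3ccccc3)cc(OCc3ccccc3)c12
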